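**Retrosynthetic overview**

1. Ring D (the 2,2-dimethyl-2H-pyran) is cut at its C3=C4 double bond and its O1–C2 bond. This gives a ring-B salicylaldehyde (formyl on C5', free hydroxyl on C4') and (2-methylprop-1-enyl)boronic acid, joined in one amine-catalysed Petasis / amine-loss / oxa-6π cascade that also builds the fully substituted O–C(CH3)2 carbon.
2. Enabling feature: the phenolic oxygen on C4' (the later pyran oxygen) is ortho to C5', the ring-B carbon that carries the later C4 of ring D. As a free hydroxyl beside a formyl group it binds boron, steers the alkenyl carbon onto the formyl carbon, expels the amine as an ortho-quinone methide and closes onto the dimethyl-substituted carbon. The C2' hydroxyl is para to the formyl group and cannot compete.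
3. The formyl group comes from magnesium-mediated ortho-formylation of the 2',4'-diol, where C5' is the only hydrogen-bearing carbon ortho to a free hydroxyl. The prenyl group on C3' is placed at the outset by directed ortho-metalation between the two MOM ethers of resorcinol.
4. The (R)-centre C3 is set by Evans alkylation of the ring-B arylacetyl imide with a ring-A 2-bromobenzyl bromide. Reductive removal of the auxiliary and Pd-catalysed intramolecular C–O coupling close ring C.
5. Ring order: rings A and B are bought as benzenes, ring C is closed in step 10, ring D in step 13; desilylation of the C7 oxygen ends the route.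

Key step: step 13

Remark: isoflavan numbering is used (ring A/ring C = the chroman with O1, C2, C3, C4 and the C7 oxygen; ring B = C1'–C6' on C3; ring D = the dimethylpyran fused at C4'–C5'); the single stereocentre C3 is read from the SMILES as (R). MOM = methoxymethyl.

**Route**

Step 1
Reactants: 1 resorcinol (benzene-1,3-diol)
Product: 2 1,3-bis(methoxymethoxy)benzene
Conditions: MOMCl (2.5 equiv), i-Pr2NEt (3 equiv), CH2Cl2, 0 °C → rt
Reagents that add atoms: chloromethyl methyl ether (MOMCl), COCCl
Why: Double O-alkylation of the phenols (Williamson-type ether formation) gives the bis-MOM ether, whose acetal oxygens direct both later metalations.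

Step 2
Reactants: 2 1,3-bis(methoxymethoxy)benzene
Product: 4 1,3-bis(methoxymethoxy)-2-(3-methylbut-2-en-1-yl)benzene, via aryllithium 3 (not isolated)
Conditions: n-BuLi (1.1 equiv), THF, 0 °C; then CuI (10 mol%), prenyl bromide, −78 °C → rt
Reagents that add atoms: 1-bromo-3-methylbut-2-ene (prenyl bromide), CC(C)=CCBr
Why: Directed ortho-metalation occurs at C2, the carbon flanked by both MOM ethers, and copper-catalysed SN2 allylation of the aryllithium should give the linear prenyl arene.

Step 3
Reactants: 4 1,3-bis(methoxymethoxy)-2-(3-methylbut-2-en-1-yl)benzene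
Product: 6 2-[2,4-bis(methoxymethoxy)-3-(3-methylbut-2-en-1-yl)phenyl]ethan-1-ol, via aryllithium 5 (not isolated)
Conditions: s-BuLi (1.2 equiv), TMEDA, THF, −78 °C; then oxirane (3 equiv, THF solution), −78 °C → rt; H2O
Reagents that add atoms: oxirane (ethylene oxide), C1CO1
Why: A second, kinetically controlled directed ortho-metalation next to one MOM ether (C4 and C6 are equivalent by symmetry) and epoxide opening by the aryllithium install the two carbons that become C3 and C2 of ring C.

Step 4
Reactants: 6 2-[2,4-bis(methoxymethoxy)-3-(3-methylbut-2-en-1-yl)phenyl]ethan-1-ol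
Product: 8 2-[2,4-bis(methoxymethoxy)-3-(3-methylbut-2-en-1-yl)phenyl]acetic acid, via arylacetaldehyde 7 (not isolated)
Conditions: TEMPO (0.2 equiv), PhI(OAc)2 (2.5 equiv), MeCN/H2O (1:1), rt
Reagents that add atoms: water, O
Why: Oxoammonium-catalysed oxidation (TEMPO/PhI(OAc)2) takes the primary alcohol through the aldehyde hydrate to the acid under nearly neutral conditions that should spare the MOM acetals and the trisubstituted alkene.

Step 5
Reactants: 8 2-[2,4-bis(methoxymethoxy)-3-(3-methylbut-2-en-1-yl)phenyl]acetic acid; 9 (R)-4-benzyloxazolidin-2-one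
Product: 11 (4R)-4-benzyl-3-{[2,4-bis(methoxymethoxy)-3-(3-methylbut-2-en-1-yl)phenyl]acetyl}oxazolidin-2-one, via mixed pivalic anhydride 10 (not isolated)
Conditions: t-BuCOCl (1.1 equiv), Et3N (2.5 equiv), THF, −20 °C; then 9 (1.0 equiv), LiCl (1.1 equiv), −20 °C → rt
Reagents that add atoms: none
Why: N-acylation of the oxazolidinone through the mixed pivalic anhydride (LiCl/Et3N activation) attaches the chiral auxiliary without a strong base.

Step 6
Reactants: 12 3-bromo-4-methylphenol
Product: 13 (3-bromo-4-methylphenoxy)triisopropylsilane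
Conditions: i-Pr3SiCl (1.1 equiv), imidazole (2 equiv), DMF, rt
Reagents that add atoms: chlorotriisopropylsilane, CC(C)[Si](Cl)(C(C)C)C(C)C
Why: O-silylation of the phenol gives a bulky aryl silyl ether that should survive base, hydride and dilute acid and is the only protecting group left for the final fluoride step.

Step 7
Reactants: 13 (3-bromo-4-methylphenoxy)triisopropylsilane
Product: 14 [3-bromo-4-(bromomethyl)phenoxy]triisopropylsilane
Conditions: NBS (1.05 equiv), AIBN (cat.), PhCF3, 85 °C
Reagents that add atoms: N-bromosuccinimide (NBS), O=C1CCC(=O)N1Br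
Why: Wohl–Ziegler radical bromination of the benzylic methyl group gives the ring-A electrophile, and the ring bromine ortho to it is kept for the later C–O coupling.

Step 8
Reactants: 11 (4R)-4-benzyl-3-{[2,4-bis(methoxymethoxy)-3-(3-methylbut-2-en-1-yl)phenyl]acetyl}oxazolidin-2-one; 14 [3-bromo-4-(bromomethyl)phenoxy]triisopropylsilane
Product: 16 (4R)-4-benzyl-3-[(2R)-2-[2,4-bis(methoxymethoxy)-3-(3-methylbut-2-en-1-yl)phenyl]-3-{2-bromo-4-[(triisopropylsilyl)oxy]phenyl}propanoyl]oxazolidin-2-one, via sodium enolate 15 (not isolated)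
Conditions: NaN(SiMe3)2 (1.1 equiv), THF, −78 °C; then 14, −78 → −30 °C
Reagents that add atoms: none
Why: Evans alkylation, in which the chelated (Z)-sodium enolate is attacked by the benzylic bromide on the face opposite the benzyl group of the (R)-auxiliary, should set the (R)-configuration of the carbon that becomes C3.

Step 9
Reactants: 16 (4R)-4-benzyl-3-[(2R)-2-[2,4-bis(methoxymethoxy)-3-(3-methylbut-2-en-1-yl)phenyl]-3-{2-bromo-4-[(triisopropylsilyl)oxy]phenyl}propanoyl]oxazolidin-2-one
Product: 17 (2R)-2-[2,4-bis(methoxymethoxy)-3-(3-methylbut-2-en-1-yl)phenyl]-3-{2-bromo-4-[(triisopropylsilyl)oxy]phenyl}propan-1-ol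
Conditions: LiBH4 (2 equiv), H2O (1 equiv), Et2O, 0 °C
Reagents that add atoms: none
Why: Reductive cleavage of the imide at the exocyclic carbonyl by LiBH4 gives the primary alcohol and releases auxiliary 9 for recovery, and the stereocentre is no longer alpha to a carbonyl group afterwards.

Step 10
Reactants: 17 (2R)-2-[2,4-bis(methoxymethoxy)-3-(3-methylbut-2-en-1-yl)phenyl]-3-{2-bromo-4-[(triisopropylsilyl)oxy]phenyl}propan-1-ol
Product: 18 {[(3R)-3-[2,4-bis(methoxymethoxy)-3-(3-methylbut-2-en-1-yl)phenyl]-3,4-dihydro-2H-chromen-7-yl]oxy}triisopropylsilane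
Conditions: Pd(OAc)2 (5 mol%), 2-(di-tert-butylphosphino)-1,1'-binaphthyl (6 mol%), Cs2CO3 (1.5 equiv), toluene, 60 °C
Reagents that add atoms: none
Why: Intramolecular Buchwald–Hartwig C–O coupling, in which zerovalent palladium inserts into the ring-A C–Br bond and C–O reductive elimination closes the six-membered ring C, should leave the neighbouring stereocentre intact because the bulky phosphine favours reductive elimination over beta-hydride elimination.

Step 11
Reactants: 18 {[(3R)-3-[2,4-bis(methoxymethoxy)-3-(3-methylbut-2-en-1-yl)phenyl]-3,4-dihydro-2H-chromen-7-yl]oxy}triisopropylsilane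
Product: 19 2-(3-methylbut-2-en-1-yl)-4-{(3R)-7-[(triisopropylsilyl)oxy]-3,4-dihydro-2H-chromen-3-yl}benzene-1,3-diol
Conditions: HCl (3 M aq, 5 equiv), MeOH, 40 °C, stopped at full conversion
Reagents that add atoms: none
Why: Acid-catalysed transacetalisation removes both MOM groups while the aryl silyl ether is stable to dilute acid, and the short mild treatment is chosen to keep the prenyl group from adding to the freed hydroxyls.

Step 12
Reactants: 19 2-(3-methylbut-2-en-1-yl)-4-{(3R)-7-[(triisopropylsilyl)oxy]-3,4-dihydro-2H-chromen-3-yl}benzene-1,3-diol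
Product: 21 2,4-dihydroxy-3-(3-methylbut-2-en-1-yl)-5-{(3R)-7-[(triisopropylsilyl)oxy]-3,4-dihydro-2H-chromen-3-yl}benzaldehyde, via hydroxymethyl phenol 20 (not isolated)
Conditions: MgCl2 (3 equiv), Et3N (6 equiv), (CH2O)n (8 equiv), MeCN, 80 °C; then 1 M aq HCl work-up
Reagents that add atoms: formaldehyde (as paraformaldehyde), C=O
Why: Casiraghi–Skattebøl ortho-formylation, in which the magnesium phenoxide delivers formaldehyde through a six-membered chelate only to a carbon ortho to a free hydroxyl, should hit C5' alone (the C2' hydroxyl lies between the substituted C1' and C3', and the ring-A oxygen is silylated), a second formaldehyde oxidising the hydroxymethyl intermediate by hydride transfer.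

Step 13
Reactants: 21 2,4-dihydroxy-3-(3-methylbut-2-en-1-yl)-5-{(3R)-7-[(triisopropylsilyl)oxy]-3,4-dihydro-2H-chromen-3-yl}benzaldehyde; 22 (2-methylprop-1-en-1-yl)boronic acid
Product: 25 2,2-dimethyl-8-(3-methylbut-2-en-1-yl)-6-{(3R)-7-[(triisopropylsilyl)oxy]-3,4-dihydro-2H-chromen-3-yl}-2H-chromen-7-ol, via Mannich adduct 23 (not isolated), via ortho-quinone methide 24 (not isolated)
Conditions: 22 (2 equiv), Bn2NH (0.4 equiv), 1,4-dioxane, 90 °C
Reagents that add atoms: none
Why: The secondary amine condenses with the formyl group on C5' to an iminium ion while the neighbouring C4' hydroxyl binds the boronic acid as a tetracoordinate boronate, a temporary B–O tether that transfers the 2-methylprop-1-enyl group intramolecularly to the iminium carbon (Petasis boronic acid Mannich reaction; this first bond becomes the C3=C4 double bond of ring D). The benzylic amine 23 then ionises thermally with push from the same phenol oxygen, which returns Bn2NH to the cycle and gives the ortho-quinone methide 24, a 1-oxatriene whose far terminus is the dimethyl-substituted carbon. A thermal disrotatory oxa-6π electrocyclisation closes ring D by joining that oxygen to the fully substituted carbon and restores the aromaticity of ring B, which drives the sequence; the closest known reaction type is the amine-catalysed condensation of salicylaldehydes with alkenylboronic acids to 2H-chromenes. No new stereocentre results (C2 of ring D carries two methyl groups and the aminated carbon of 23 becomes planar again), and the (R)-centre at C3 of ring C is remote and bears no acidic hydrogen. The step needs regioselectivity between the two ring-B hydroxyls and chemoselectivity against the prenyl alkene and ring A: only the C4' oxygen is ortho to the formyl carbon, the C2' hydroxyl is para to it and flanked by substituted carbons, the isolated prenyl double bond does not react with a boronate/iminium pair, and the silyl ether keeps ring A from intercepting the quinone methide.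

Step 14
Reactants: 25 2,2-dimethyl-8-(3-methylbut-2-en-1-yl)-6-{(3R)-7-[(triisopropylsilyl)oxy]-3,4-dihydro-2H-chromen-3-yl}-2H-chromen-7-ol
Product: 26 (3R)-3-[7-hydroxy-2,2-dimethyl-8-(3-methylbut-2-en-1-yl)-2H-chromen-6-yl]-3,4-dihydro-2H-chromen-7-ol (CNP0331403.1)
Conditions: Bu4NF (1.1 equiv), AcOH (1.1 equiv), THF, 0 °C
Reagents that add atoms: none
Why: Fluoride-induced cleavage of the aryl silyl ether frees the C7 hydroxyl under buffered, non-acidic conditions that should leave ring D, the prenyl group and the stereocentre untouched.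

**Compound list**

1 | resorcinol (benzene-1,3-diol) | Oc1cccc(O)c1 | starting material
2 | 1,3-bis(methoxymethoxy)benzene | COCOc1cccc(OCOC)c1 | intermediate
3 | [2,6-bis(methoxymethoxy)phenyl]lithium | [Li]c1c(OCOC)cccc1OCOC | intermediate
4 | 1,3-bis(methoxymethoxy)-2-(3-methylbut-2-en-1-yl)benzene | COCOc1cccc(OCOC)c1CC=C(C)C | intermediate
5 | [2,4-bis(methoxymethoxy)-3-(3-methylbut-2-en-1-yl)phenyl]lithium | [Li]c1ccc(OCOC)c(CC=C(C)C)c1OCOC | intermediate
6 | 2-[2,4-bis(methoxymethoxy)-3-(3-methylbut-2-en-1-yl)phenyl]ethan-1-ol | OCCc1ccc(OCOC)c(CC=C(C)C)c1OCOC | intermediate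
7 | 2-[2,4-bis(methoxymethoxy)-3-(3-methylbut-2-en-1-yl)phenyl]acetaldehyde | O=CCc1ccc(OCOC)c(CC=C(C)C)c1OCOC | intermediate
8 | 2-[2,4-bis(methoxymethoxy)-3-(3-methylbut-2-en-1-yl)phenyl]acetic acid | OC(=O)Cc1ccc(OCOC)c(CC=C(C)C)c1OCOC | intermediate
9 | (R)-4-benzyloxazolidin-2-one | O=C1N[C@H](Cc2ccccc2)CO1 | starting material
10 | mixed anhydride of acid 8 with pivalic acid | CC(C)(C)C(=O)OC(=O)Cc1ccc(OCOC)c(CC=C(C)C)c1OCOC | intermediate
11 | (4R)-4-benzyl-3-{[2,4-bis(methoxymethoxy)-3-(3-methylbut-2-en-1-yl)phenyl]acetyl}oxazolidin-2-one | COCOc1ccc(CC(=O)N2[C@H](Cc3ccccc3)COC2=O)c(OCOC)c1CC=C(C)C | intermediate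
12 | 3-bromo-4-methylphenol | Cc1ccc(O)cc1Br | starting material
13 | (3-bromo-4-methylphenoxy)triisopropylsilane | Cc1ccc(O[Si](C(C)C)(C(C)C)C(C)C)cc1Br | intermediate
14 | [3-bromo-4-(bromomethyl)phenoxy]triisopropylsilane | BrCc1ccc(O[Si](C(C)C)(C(C)C)C(C)C)cc1Br | intermediate
15 | sodium (Z)-enolate of imide 11 | [Na+].[O-]/C(=C\c1ccc(OCOC)c(CC=C(C)C)c1OCOC)N1[C@H](Cc2ccccc2)COC1=O | intermediate
16 | (4R)-4-benzyl-3-[(2R)-2-[2,4-bis(methoxymethoxy)-3-(3-methylbut-2-en-1-yl)phenyl]-3-{2-bromo-4-[(triisopropylsilyl)oxy]phenyl}propanoyl]oxazolidin-2-one | COCOc1ccc([C@@H](Cc2ccc(O[Si](C(C)C)(C(C)C)C(C)C)cc2Br)C(=O)N2[C@H](Cc3ccccc3)COC2=O)c(OCOC)c1CC=C(C)C | intermediate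
17 | (2R)-2-[2,4-bis(methoxymethoxy)-3-(3-methylbut-2-en-1-yl)phenyl]-3-{2-bromo-4-[(triisopropylsilyl)oxy]phenyl}propan-1-ol | COCOc1ccc([C@@H](Cc2ccc(O[Si](C(C)C)(C(C)C)C(C)C)cc2Br)CO)c(OCOC)c1CC=C(C)C | intermediate
18 | {[(3R)-3-[2,4-bis(methoxymethoxy)-3-(3-methylbut-2-en-1-yl)phenyl]-3,4-dihydro-2H-chromen-7-yl]oxy}triisopropylsilane | COCOc1ccc([C@@H]2COc3cc(O[Si](C(C)C)(C(C)C)C(C)C)ccc3C2)c(OCOC)c1CC=C(C)C | intermediate
19 | 2-(3-methylbut-2-en-1-yl)-4-{(3R)-7-[(triisopropylsilyl)oxy]-3,4-dihydro-2H-chromen-3-yl}benzene-1,3-diol | CC(C)=CCc1c(O)ccc([C@@H]2COc3cc(O[Si](C(C)C)(C(C)C)C(C)C)ccc3C2)c1O | intermediate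
20 | 4-(hydroxymethyl)-2-(3-methylbut-2-en-1-yl)-6-{(3R)-7-[(triisopropylsilyl)oxy]-3,4-dihydro-2H-chromen-3-yl}benzene-1,3-diol (formed as its magnesium salt) | CC(C)=CCc1c(O)c(CO)cc([C@@H]2COc3cc(O[Si](C(C)C)(C(C)C)C(C)C)ccc3C2)c1O | intermediate
21 | 2,4-dihydroxy-3-(3-methylbut-2-en-1-yl)-5-{(3R)-7-[(triisopropylsilyl)oxy]-3,4-dihydro-2H-chromen-3-yl}benzaldehyde | CC(C)=CCc1c(O)c(C=O)cc([C@@H]2COc3cc(O[Si](C(C)C)(C(C)C)C(C)C)ccc3C2)c1O | intermediate
22 | (2-methylprop-1-en-1-yl)boronic acid | CC(C)=CB(O)O | starting material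
23 | 4-[1-(dibenzylamino)-3-methylbut-2-en-1-yl]-2-(3-methylbut-2-en-1-yl)-6-{(3R)-7-[(triisopropylsilyl)oxy]-3,4-dihydro-2H-chromen-3-yl}benzene-1,3-diol (both epimers at the aminated carbon) | CC(C)=CCc1c(O)c(C(C=C(C)C)N(Cc2ccccc2)Cc2ccccc2)cc([C@@H]2COc3cc(O[Si](C(C)C)(C(C)C)C(C)C)ccc3C2)c1O | intermediate
24 | 3-hydroxy-2-(3-methylbut-2-en-1-yl)-6-(3-methylbut-2-en-1-ylidene)-4-{(3R)-7-[(triisopropylsilyl)oxy]-3,4-dihydro-2H-chromen-3-yl}cyclohexa-2,4-dien-1-one (ortho-quinone methide) | CC(C)=CCC1=C(O)C([C@@H]2COc3cc(O[Si](C(C)C)(C(C)C)C(C)C)ccc3C2)=CC(=CC=C(C)C)C1=O | intermediate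
25 | 2,2-dimethyl-8-(3-methylbut-2-en-1-yl)-6-{(3R)-7-[(triisopropylsilyl)oxy]-3,4-dihydro-2H-chromen-3-yl}-2H-chromen-7-ol | CC(C)=CCc1c(O)c([C@@H]2COc3cc(O[Si](C(C)C)(C(C)C)C(C)C)ccc3C2)cc2c1OC(C)(C)C=C2 | intermediate
26 | (3R)-3-[7-hydroxy-2,2-dimethyl-8-(3-methylbut-2-en-1-yl)-2H-chromen-6-yl]-3,4-dihydro-2H-chromen-7-ol | CC(C)=CCc1c(O)c([C@@H]2COc3cc(O)ccc3C2)cc2c1OC(C)(C)C=C2 | target

**Step count**

Total: 14 steps. Longest linear sequence: 12 steps (steps 1–5, then 8–14); the ring-A branch (steps 6–7) joins at step 8.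

**Steps most likely to fail, with fallbacks**

Step 13 (key step). Iminium formation and alkenyl transfer may be slow on an aldehyde deactivated by one ortho and one para hydroxyl, so protodeboronation of the boronic acid or intermolecular capture of the quinone methide could outrun ring closure. The fallback replaces the three-component cascade by organomagnesium addition followed by dehydrative electrocyclisation. It sets out from 21: excess 2-methylprop-1-enylmagnesium bromide (THF, 0 °C → rt; two equivalents are consumed by the phenols) should give the benzylic allylic alcohol F1. Warming F1 in toluene (80 °C, trace of pyridinium p-toluenesulfonate) should expel water to the same ortho-quinone methide 24, which closes to 25, where the route is rejoined.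

Step 11. During acidic acetal cleavage the freed C2' or C4' hydroxyl may add to the protonated prenyl double bond (chroman formation), or cleavage may stall before both MOM groups are gone. The fallback avoids Brønsted acid by exchanging the acetals for silyl groups under buffered aprotic conditions. It sets out from 18: Me3SiOTf and 2,2'-bipyridyl in MeCN at 0 °C should convert both aryl MOM ethers into the bis(trimethylsilyl) ether F2. Addition of water should then hydrolyse the two labile aryl trimethylsilyl ethers, but not the triisopropylsilyl ether, to 19, where the route is rejoined.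

Step 10. Beta-hydride elimination from the palladium alkoxide may compete with C–O reductive elimination, which would reduce the aryl bromide and oxidise the alcohol to an epimerisable alpha-aryl aldehyde; carbonate or alkoxide may also attack the silyl ether. The fallback turns the aryl bromide into a phenol and closes ring C by SN2 displacement at the primary carbon. It sets out from 17: Miyaura borylation (B2pin2, PdCl2(dppf), KOAc, dioxane, 80 °C) should give the pinacol boronate F3. Oxidation (NaBO3·4H2O, THF/H2O, rt) should give the phenol F4, and Mitsunobu cyclisation (PPh3, DIAD, THF, 0 °C → rt) should give 18, where the route is rejoined.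

**Further compounds**

F1 | step 13 | 4-(1-hydroxy-3-methylbut-2-en-1-yl)-2-(3-methylbut-2-en-1-yl)-6-{(3R)-7-[(triisopropylsilyl)oxy]-3,4-dihydro-2H-chromen-3-yl}benzene-1,3-diol (both epimers at the carbinol carbon) | CC(C)=CCc1c(O)c(C(O)C=C(C)C)cc([C@@H]2COc3cc(O[Si](C(C)C)(C(C)C)C(C)C)ccc3C2)c1O
F2 | step 11 | {[(3R)-3-[3-(3-methylbut-2-en-1-yl)-2,4-bis(trimethylsilyloxy)phenyl]-3,4-dihydro-2H-chromen-7-yl]oxy}triisopropylsilane | CC(C)=CCc1c(O[Si](C)(C)C)ccc([C@@H]2COc3cc(O[Si](C(C)C)(C(C)C)C(C)C)ccc3C2)c1O[Si](C)(C)C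
F3 | step 10 | (2R)-2-[2,4-bis(methoxymethoxy)-3-(3-methylbut-2-en-1-yl)phenyl]-3-{2-(4,4,5,5-tetramethyl-1,3,2-dioxaborolan-2-yl)-4-[(triisopropylsilyl)oxy]phenyl}propan-1-ol | COCOc1ccc([C@@H](Cc2ccc(O[Si](C(C)C)(C(C)C)C(C)C)cc2B2OC(C)(C)C(C)(C)O2)CO)c(OCOC)c1CC=C(C)C
F4 | step 10 | 2-{(2R)-2-[2,4-bis(methoxymethoxy)-3-(3-methylbut-2-en-1-yl)phenyl]-3-hydroxypropyl}-5-[(triisopropylsilyl)oxy]phenol | COCOc1ccc([C@@H](Cc2ccc(O[Si](C(C)C)(C(C)C)C(C)C)cc2O)CO)c(OCOC)c1CC=C(C)C
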